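The route rests on cutting the bond between oxolane C-2 and the exocyclic carbinol carbon. C-2 bears the ring oxygen O-1 and lies γ to C-5, so with C-5 raised to the lactone level and C-3/C-4 as an enol double bond the ring becomes an aromatic 2-silyloxyfuran. Its catalytic asymmetric vinylogous Mukaiyama aldol addition to 3,4-dimethoxybenzaldehyde forms that bond and sets C-2 and the carbinol centre (erythro) in one operation. The precursor is a flat, achiral 3-silyloxy-4-(4-methoxyphenyl)-2-silyloxyfuran. The extra unsaturation is then used up: hydrogenation anti to the new side chain gives the all-cis ring, and the lactone carbonyl is reduced to CH2.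

Key step: step 3

Assumption: the appropriate pseudoenantiomer of the thiourea ammonium carboxylate is taken to join the Re face of furan C-5 to the Si face of the aldehyde on this substrate; one calibration run settles the choice between the quinine- and quinidine-derived salts.

Step 1
Reactants: 1 4-methoxyphenylpyruvic acid; 2 formaldehyde (37% aqueous)
Product: 3 3-hydroxy-4-(4-methoxyphenyl)furan-2(5H)-one
Conditions: aq. HCHO (1.1 equiv), K2CO3 (1.1 equiv), H2O, rt; then conc. HCl, 0 °C → rt
Reagents that add atoms: none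
Why: Aldol hydroxymethylation of the benzylic carbon of the arylpyruvate, then acid-induced lactonisation and enolisation to the aryl-conjugated 3-hydroxybutenolide (aldol–lactonisation); no stereocenter is formed.

Step 2
Reactants: 3 3-hydroxy-4-(4-methoxyphenyl)furan-2(5H)-one
Product: 5 3-(tert-butyldimethylsilyloxy)-4-(4-methoxyphenyl)-2-(trimethylsilyloxy)furan, via enol TBS ether 4 (not isolated)
Conditions: TBSCl, Et3N, cat. DMAP, CH2Cl2, 0 °C → rt; then TMSOTf, Et3N, 0 °C; pentane, filtration under Ar, used crude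
Reagents that add atoms: tert-butyldimethylsilyl chloride CC(C)(C)[Si](C)(C)Cl; trimethylsilyl trifluoromethanesulfonate C[Si](C)(C)OS(=O)(=O)C(F)(F)F
Why: The acidic enol hydroxyl is O-silylated first, then soft enolisation (TMSOTf/Et3N) removes a γ-proton of butenolide 4 and silylates the lactone oxygen to give the aromatic 2-silyloxyfuran (silyl dienol ether formation); no stereocenter is formed.

Step 3
Reactants: 5 3-(tert-butyldimethylsilyloxy)-4-(4-methoxyphenyl)-2-(trimethylsilyloxy)furan; 6 3,4-dimethoxybenzaldehyde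
Product: 8 (5S)-3-(tert-butyldimethylsilyloxy)-5-[(R)-(3,4-dimethoxyphenyl)(hydroxy)methyl]-4-(4-methoxyphenyl)furan-2(5H)-one, via aldol TMS ether 7 (not isolated)
Conditions: salt of 9-amino(9-deoxy)epiquinine or 9-amino(9-deoxy)epiquinidine N-[3,5-bis(trifluoromethyl)phenyl]thiourea with CF3CO2H (10 mol%, the one pseudoenantiomer that leads to 8), CH2Cl2, −20 °C; then aq. citric acid, MeOH, 0 °C
Reagents that add atoms: none
Why: Vinylogous Mukaiyama aldol reaction: the carboxylate of the catalyst salt attacks the trimethylsilyl group on O-2 of furan 5 (a silyl ketene acetal oxygen, far more labile than the hindered enol TBS ether on O-3) and releases an ammonium-paired furan-2-olate, whose C-5 adds to the thiourea-bound aldehyde carbon of 6, after which silyl transfer to the aldolate oxygen gives 7 and returns the carboxylate. The closest known reaction type is the anti-selective asymmetric vinylogous aldol addition of 2-silyloxyfurans to aromatic aldehydes under cinchona thiourea ammonium carboxylate catalysis. No ring is closed; the aromatic furan becomes the butenolide ring whose C-5 is the later oxolane C-2. Both new stereocenters are set by the catalyst-organised open transition state, in which the Re face of furan C-5 meets the Si face of the aldehyde, the dimethoxyphenyl group lies antiperiplanar to C-4 (away from the anisyl group) and the aldehyde oxygen lies antiperiplanar to the ring oxygen, which should lead to the erythro pair (5S, carbinol R). The step needs γ over α regioselectivity, secured because C-5 is the only unsubstituted dienolate terminus while C-3 is blocked by OTBS, and anti over syn selectivity, secured by the ion-pair activation (no Lewis acid on the aldehyde oxygen that would draw it over the ring).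

Step 4
Reactants: 8 (5S)-3-(tert-butyldimethylsilyloxy)-5-[(R)-(3,4-dimethoxyphenyl)(hydroxy)methyl]-4-(4-methoxyphenyl)furan-2(5H)-one
Product: 9 (5S)-3-(tert-butyldimethylsilyloxy)-5-[(R)-(tert-butyldimethylsilyloxy)(3,4-dimethoxyphenyl)methyl]-4-(4-methoxyphenyl)furan-2(5H)-one
Conditions: TBSOTf, 2,6-lutidine, CH2Cl2, −78 → 0 °C
Reagents that add atoms: tert-butyldimethylsilyl trifluoromethanesulfonate CC(C)(C)[Si](C)(C)OS(=O)(=O)C(F)(F)F
Why: Silyl ether formation at the secondary benzylic alcohol with a silyl triflate and a weak hindered base, which should leave the acidic γ-hydrogen and both stereocenters untouched.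

Step 5
Reactants: 9 (5S)-3-(tert-butyldimethylsilyloxy)-5-[(R)-(tert-butyldimethylsilyloxy)(3,4-dimethoxyphenyl)methyl]-4-(4-methoxyphenyl)furan-2(5H)-one
Product: 10 (3S,4S,5S)-3-(tert-butyldimethylsilyloxy)-5-[(R)-(tert-butyldimethylsilyloxy)(3,4-dimethoxyphenyl)methyl]-4-(4-methoxyphenyl)oxolan-2-one (all-cis lactone)
Conditions: H2 (50 bar), 10% Pd/C, EtOAc, rt
Reagents that add atoms: none
Why: Heterogeneous syn hydrogenation of the tetrasubstituted butenolide double bond from the ring face opposite the bulky C-5 side chain (as in the reduction of ascorbic-acid-type butenolides to all-cis lactones) places OTBS at C-3, the anisyl group at C-4 and the side chain at C-5 all cis, which sets C-3 and C-4.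

Step 6
Reactants: 10 (3S,4S,5S)-3-(tert-butyldimethylsilyloxy)-5-[(R)-(tert-butyldimethylsilyloxy)(3,4-dimethoxyphenyl)methyl]-4-(4-methoxyphenyl)oxolan-2-one
Product: 12 (2S,3S,4S)-4-(tert-butyldimethylsilyloxy)-2-[(R)-(tert-butyldimethylsilyloxy)(3,4-dimethoxyphenyl)methyl]-3-(4-methoxyphenyl)oxolane (all-cis), via lactol 11 (not isolated)
Conditions: DIBAL-H, CH2Cl2, −78 °C; then Et3SiH, BF3·OEt2, −78 → −40 °C
Reagents that add atoms: none
Why: Partial reduction of the lactone to lactol 11 and ionic hydrogenation of the derived cyclic oxocarbenium ion turn C=O into CH2 at a carbon that carries no stereocenter, so the four existing centres are untouched.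

Step 7
Reactants: 12 (2S,3S,4S)-4-(tert-butyldimethylsilyloxy)-2-[(R)-(tert-butyldimethylsilyloxy)(3,4-dimethoxyphenyl)methyl]-3-(4-methoxyphenyl)oxolane
Product: 13 (3S,4R,5S)-5-[(R)-(3,4-dimethoxyphenyl)(hydroxy)methyl]-4-(4-methoxyphenyl)oxolan-3-ol
Conditions: TBAF, THF, 0 °C → rt
Reagents that add atoms: none
Why: Fluoride-induced cleavage of both silyl ethers (desilylation) frees the two hydroxyl groups without touching any stereocenter.

Compound list
1 | 4-methoxyphenylpyruvic acid | COc1ccc(CC(=O)C(=O)O)cc1 | starting material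
2 | formaldehyde | C=O | starting material
3 | 3-hydroxy-4-(4-methoxyphenyl)furan-2(5H)-one | COc1ccc(C2=C(O)C(=O)OC2)cc1 | intermediate
4 | 3-(tert-butyldimethylsilyloxy)-4-(4-methoxyphenyl)furan-2(5H)-one (not isolated) | COc1ccc(C2=C(O[Si](C)(C)C(C)(C)C)C(=O)OC2)cc1 | intermediate
5 | 3-(tert-butyldimethylsilyloxy)-4-(4-methoxyphenyl)-2-(trimethylsilyloxy)furan | COc1ccc(-c2coc(O[Si](C)(C)C)c2O[Si](C)(C)C(C)(C)C)cc1 | intermediate
6 | 3,4-dimethoxybenzaldehyde | COc1ccc(C=O)cc1OC | starting material
7 | (5S)-3-(tert-butyldimethylsilyloxy)-5-[(R)-(3,4-dimethoxyphenyl)(trimethylsilyloxy)methyl]-4-(4-methoxyphenyl)furan-2(5H)-one (not isolated) | COc1ccc(C2=C(O[Si](C)(C)C(C)(C)C)C(=O)O[C@@H]2[C@H](O[Si](C)(C)C)c3ccc(OC)c(OC)c3)cc1 | intermediate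
8 | (5S)-3-(tert-butyldimethylsilyloxy)-5-[(R)-(3,4-dimethoxyphenyl)(hydroxy)methyl]-4-(4-methoxyphenyl)furan-2(5H)-one | COc1ccc(C2=C(O[Si](C)(C)C(C)(C)C)C(=O)O[C@@H]2[C@H](O)c3ccc(OC)c(OC)c3)cc1 | intermediate
9 | (5S)-3-(tert-butyldimethylsilyloxy)-5-[(R)-(tert-butyldimethylsilyloxy)(3,4-dimethoxyphenyl)methyl]-4-(4-methoxyphenyl)furan-2(5H)-one | COc1ccc(C2=C(O[Si](C)(C)C(C)(C)C)C(=O)O[C@@H]2[C@H](O[Si](C)(C)C(C)(C)C)c3ccc(OC)c(OC)c3)cc1 | intermediate
10 | (3S,4S,5S)-3-(tert-butyldimethylsilyloxy)-5-[(R)-(tert-butyldimethylsilyloxy)(3,4-dimethoxyphenyl)methyl]-4-(4-methoxyphenyl)oxolan-2-one, all-cis | COc1ccc([C@H]2[C@@H]([C@H](O[Si](C)(C)C(C)(C)C)c3ccc(OC)c(OC)c3)OC(=O)[C@H]2O[Si](C)(C)C(C)(C)C)cc1 | intermediate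
11 | (3S,4S,5S)-3-(tert-butyldimethylsilyloxy)-5-[(R)-(tert-butyldimethylsilyloxy)(3,4-dimethoxyphenyl)methyl]-4-(4-methoxyphenyl)oxolan-2-ol, both C-2 epimers (not isolated) | COc1ccc([C@H]2[C@@H]([C@H](O[Si](C)(C)C(C)(C)C)c3ccc(OC)c(OC)c3)OC(O)[C@H]2O[Si](C)(C)C(C)(C)C)cc1 | intermediate
12 | (2S,3S,4S)-4-(tert-butyldimethylsilyloxy)-2-[(R)-(tert-butyldimethylsilyloxy)(3,4-dimethoxyphenyl)methyl]-3-(4-methoxyphenyl)oxolane, all-cis | COc1ccc([C@H]2[C@@H]([C@H](O[Si](C)(C)C(C)(C)C)c3ccc(OC)c(OC)c3)OC[C@H]2O[Si](C)(C)C(C)(C)C)cc1 | intermediate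
13 | (3S,4R,5S)-5-[(R)-(3,4-dimethoxyphenyl)(hydroxy)methyl]-4-(4-methoxyphenyl)oxolan-3-ol | COc1ccc([C@H]2[C@@H]([C@H](O)c3ccc(OC)c(OC)c3)OC[C@H]2O)cc1 | target

Total step count: 7. Longest linear sequence: 7 steps (1 → 13).

Steps most likely to fail

Step 3. The anisyl group next to the reacting C-5 and the low electrophilicity of the electron-rich aldehyde may blur the anti/syn discrimination at the carbinol carbon while facial control at C-5 still holds. The fallback no longer asks the aldol for the carbinol configuration but sets it by a late chelation-controlled ketone reduction. It sets out from compound 8 as then obtained, that is, mixed with the syn adduct F1. The mixture is taken unseparated through the conditions of steps 4 to 7, which should carry F1 through bis-silyl ether F2, all-cis lactone F3, lactol F4 and oxolane F5 to the epimeric diol F6, alongside 9 to 13. Activated MnO2 (CH2Cl2, rt) should then oxidise only the electron-rich benzylic carbinol of both epimers to the single aryl ketone F7. Zn(BH4)2 (Et2O, −20 °C) should reduce F7 through the five-membered zinc chelate between the ketone oxygen and ring O-1, with hydride entering from the side of H-2; this gives the erythro alcohol and comes back to compound 13.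

Step 5. The tetrasubstituted alkene, flanked by two silyl ethers and an aryl group, may fail to reach the catalyst surface, and forcing conditions may then cleave the benzylic C–O bond by hydrogenolysis. The fallback hydrogenates the unprotected enol instead and sets out from compound 8. TBAF buffered with AcOH (THF, 0 °C) removes the enol silyl group to give the free enol diol F8. Hydrogenation of this much less hindered 3-hydroxybutenolide (5% Rh/Al2O3, H2 4 bar, EtOAc, rt) should again add hydrogen anti to the C-5 side chain and give the all-cis dihydroxy lactone F9. Double silylation (TBSOTf, 2,6-lutidine, CH2Cl2, −78 → 0 °C) comes back to compound 10.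

Step 6. The Lewis acid may ionise the electron-rich benzylic C–O bond, or the oxocarbenium ion may be intercepted by the dimethoxyphenyl ring (Friedel–Crafts closure) before hydride transfer. The fallback avoids every cationic intermediate and sets out from compound 10. LiBH4 (THF, 0 °C → rt) opens the lactone to the 1,4-diol F10. TsCl in pyridine (0 → 50 °C) sulfonylates only the primary hydroxyl to the monotosylate F11, which is not isolated. The remaining secondary hydroxyl displaces the tosylate in a 5-exo-tet closure that breaks no bond at a stereocenter and comes back to compound 12.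

Further compounds
F1 | step 3 | (5S)-3-(tert-butyldimethylsilyloxy)-5-[(S)-(3,4-dimethoxyphenyl)(hydroxy)methyl]-4-(4-methoxyphenyl)furan-2(5H)-one | COc1ccc(C2=C(O[Si](C)(C)C(C)(C)C)C(=O)O[C@@H]2[C@@H](O)c3ccc(OC)c(OC)c3)cc1
F2 | step 3 | (5S)-3-(tert-butyldimethylsilyloxy)-5-[(S)-(tert-butyldimethylsilyloxy)(3,4-dimethoxyphenyl)methyl]-4-(4-methoxyphenyl)furan-2(5H)-one | COc1ccc(C2=C(O[Si](C)(C)C(C)(C)C)C(=O)O[C@@H]2[C@@H](O[Si](C)(C)C(C)(C)C)c3ccc(OC)c(OC)c3)cc1
F3 | step 3 | (3S,4S,5S)-3-(tert-butyldimethylsilyloxy)-5-[(S)-(tert-butyldimethylsilyloxy)(3,4-dimethoxyphenyl)methyl]-4-(4-methoxyphenyl)oxolan-2-one | COc1ccc([C@H]2[C@@H]([C@@H](O[Si](C)(C)C(C)(C)C)c3ccc(OC)c(OC)c3)OC(=O)[C@H]2O[Si](C)(C)C(C)(C)C)cc1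
F4 | step 3 | (3S,4S,5S)-3-(tert-butyldimethylsilyloxy)-5-[(S)-(tert-butyldimethylsilyloxy)(3,4-dimethoxyphenyl)methyl]-4-(4-methoxyphenyl)oxolan-2-ol | COc1ccc([C@H]2[C@@H]([C@@H](O[Si](C)(C)C(C)(C)C)c3ccc(OC)c(OC)c3)OC(O)[C@H]2O[Si](C)(C)C(C)(C)C)cc1
F5 | step 3 | (2S,3S,4S)-4-(tert-butyldimethylsilyloxy)-2-[(S)-(tert-butyldimethylsilyloxy)(3,4-dimethoxyphenyl)methyl]-3-(4-methoxyphenyl)oxolane | COc1ccc([C@H]2[C@@H]([C@@H](O[Si](C)(C)C(C)(C)C)c3ccc(OC)c(OC)c3)OC[C@H]2O[Si](C)(C)C(C)(C)C)cc1
F6 | step 3 | (3S,4R,5S)-5-[(S)-(3,4-dimethoxyphenyl)(hydroxy)methyl]-4-(4-methoxyphenyl)oxolan-3-ol | COc1ccc([C@H]2[C@@H]([C@@H](O)c3ccc(OC)c(OC)c3)OC[C@H]2O)cc1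
F7 | step 3 | (3,4-dimethoxyphenyl)[(2S,3R,4S)-4-hydroxy-3-(4-methoxyphenyl)oxolan-2-yl]methanone | COc1ccc([C@H]2[C@@H](C(=O)c3ccc(OC)c(OC)c3)OC[C@H]2O)cc1
F8 | step 5 | (5S)-5-[(R)-(3,4-dimethoxyphenyl)(hydroxy)methyl]-3-hydroxy-4-(4-methoxyphenyl)furan-2(5H)-one | COc1ccc(C2=C(O)C(=O)O[C@@H]2[C@H](O)c3ccc(OC)c(OC)c3)cc1
F9 | step 5 | (3S,4R,5S)-5-[(R)-(3,4-dimethoxyphenyl)(hydroxy)methyl]-3-hydroxy-4-(4-methoxyphenyl)oxolan-2-one | COc1ccc([C@H]2[C@@H]([C@H](O)c3ccc(OC)c(OC)c3)OC(=O)[C@H]2O)cc1
F10 | step 6 | (2S,3S,4S,5R)-2,5-bis(tert-butyldimethylsilyloxy)-5-(3,4-dimethoxyphenyl)-3-(4-methoxyphenyl)pentane-1,4-diol | COc1ccc([C@@H]([C@@H]([C@H](O[Si](C)(C)C(C)(C)C)c2ccc(OC)c(OC)c2)O)[C@@H](CO)O[Si](C)(C)C(C)(C)C)cc1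
F11 | step 6 | (2S,3S,4S,5R)-2,5-bis(tert-butyldimethylsilyloxy)-5-(3,4-dimethoxyphenyl)-4-hydroxy-3-(4-methoxyphenyl)pentyl 4-methylbenzenesulfonate | COc1ccc([C@@H]([C@@H]([C@H](O[Si](C)(C)C(C)(C)C)c2ccc(OC)c(OC)c2)O)[C@@H](COS(=O)(=O)c2ccc(C)cc2)O[Si](C)(C)C(C)(C)C)cc1
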